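**Retrosynthetic overview**
1. Target 15 comes from 14 by BBr3 cleavage of the three ring-E methyl ethers.
2. 14 comes from the octa-aldehyde 12 by one ninefold peracid oxidation (8 × Baeyer–Villiger/Dakin of ArCHO, 1 × C–B oxidation). All eight inner hydroxyls travel as formyl groups.
3. 12 comes from four iterative SNAr etherifications that cut the hindered C–O bond of every ether (the carbon flanked by two oxygens), not the unhindered one an Ullmann plan would cut. The electrophile each time is 2-fluoro-5-borylisophthalaldehyde 4, whose CHO groups activate the fluoride and whose Bpin is the masked next phenol.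
4. 4 comes from Ir-catalysed C–H borylation of 2-fluoroisophthalaldehyde 1.
5. No ring is formed; the arenes are added in the order E, D, C, B, A.

Assumption: the target has no stereocentre and no stable atropisomer, so it is achiral and "single enantiomer" needs no stereocontrol.

**Step 1**
Reactants: 1 2-fluoroisophthalaldehyde
Product: 4 2-fluoro-5-(4,4,5,5-tetramethyl-1,3,2-dioxaborolan-2-yl)isophthalaldehyde, via bis(N-tert-butylaldimine) 2 (not isolated), via 5-boryl bis(N-tert-butylaldimine) 3 (not isolated)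
Conditions: t-BuNH2 (2.2 equiv), 4 Å MS, THF, rt; then [Ir(OMe)(cod)]2 (1.5 mol %), 3,4,7,8-Me4-phen (3 mol %), B2pin2 (1.0 equiv), THF, 70 °C; then 1 M aq HCl, THF, rt
Reagents that add atoms: bis(pinacolato)diboron, CC1(C)OB(OC1(C)C)B1OC(C)(C)C(C)(C)O1; water, O
Why: Transient aldimine protection keeps the formyl groups from being reduced during a sterically controlled Ir-catalysed C–H borylation, which goes to C5 because it is the only C–H without an ortho substituent, and mild acid then returns the aldehydes.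

**Step 2**
Reactants: 5 3,4,5-trimethoxyphenol (1.05 equiv); 4 2-fluoro-5-(pinacolboryl)isophthalaldehyde
Product: 7 5-hydroxy-2-(3,4,5-trimethoxyphenoxy)isophthalaldehyde, via dimer boronate 6 (not isolated)
Conditions: K2CO3, DMF, 40 °C until 4 is consumed; then NMO (3 equiv), rt to 50 °C; 1 M HCl work-up
Reagents that add atoms: N-methylmorpholine N-oxide, C[N+]1([O-])CCOCC1
Why: SNAr works at the hindered carbon because two ortho formyl groups and the para boryl group stabilise the Meisenheimer complex, and the N-oxide then oxidises only the C–B bond (boron-ate 1,2-aryl shift) without touching the aldehydes.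

**Step 3**
Reactants: 7 E–D phenol (1.05 equiv); 4 2-fluoro-5-(pinacolboryl)isophthalaldehyde
Product: 9 5-(2,6-diformyl-4-hydroxyphenoxy)-2-(3,4,5-trimethoxyphenoxy)isophthalaldehyde, via trimer boronate 8 (not isolated)
Conditions: K2CO3, DMSO, 50 °C until 4 is consumed; then NMO (3 equiv), rt to 50 °C; 1 M HCl work-up
Reagents that add atoms: N-methylmorpholine N-oxide, C[N+]1([O-])CCOCC1
Why: The same SNAr then N-oxide C–B oxidation sequence; the 3,5-diformylphenoxide is a weaker nucleophile but the doubly ortho-activated fluoride is far more reactive than any aryl ether carbon, so the low temperature avoids ether exchange.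

**Step 4**
Reactants: 9 E–D–C phenol (1.05 equiv); 4 2-fluoro-5-(pinacolboryl)isophthalaldehyde
Product: 11 5-[2,6-diformyl-4-(2,6-diformyl-4-hydroxyphenoxy)phenoxy]-2-(3,4,5-trimethoxyphenoxy)isophthalaldehyde, via tetramer boronate 10 (not isolated)
Conditions: K2CO3, DMSO, 50 °C until 4 is consumed; then NMO (3 equiv), rt to 50 °C; 1 M HCl work-up
Reagents that add atoms: N-methylmorpholine N-oxide, C[N+]1([O-])CCOCC1
Why: Third iteration of the SNAr then N-oxide C–B oxidation sequence, with the same activation and the same chemoselectivity as in step 3.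

**Step 5**
Reactants: 11 E–D–C–B phenol; 4 2-fluoro-5-(pinacolboryl)isophthalaldehyde (1.2 equiv)
Product: 12 E–D–C–B–A octa-aldehyde boronate (ring A = 2,6-diformyl-4-(pinacolboryl)phenoxy)
Conditions: K2CO3, DMSO, 50 °C
Reagents that add atoms: none
Why: Fourth SNAr of the same kind; the product has no free OH, so it cannot over-arylate, and the boronate is kept for the global oxidation.

**Step 6**
Reactants: 12 octa-aldehyde boronate
Product: 14 nonaol trimethyl ether (all CHO and Bpin replaced by OH), via octaformate borate 13 (not isolated)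
Conditions: mCPBA (14 equiv), CH2Cl2, 0 to 40 °C; aq Na2S2O3 wash; then 1.25 M HCl in MeOH, rt, Ar
Reagents that add atoms: meta-chloroperoxybenzoic acid, OOC(=O)c1cccc(Cl)c1
Why: Each formyl group is ortho to an aryloxy donor, so the Criegee adducts collapse by aryl migration (Baeyer–Villiger/Dakin oxidation) to aryl formates while the peracid also oxidises the C–B bond, and acidic methanolysis frees all nine hydroxyls without exposing the polyphenol to base.

**Step 7**
Reactants: 14 nonaol trimethyl ether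
Product: 15 target CNP0308003.0
Conditions: BBr3 (20 equiv), CH2Cl2, −78 °C to rt; MeOH then H2O; Sephadex LH-20 or C18 under Ar
Reagents that add atoms: none
Why: Lewis-acid ether cleavage by BBr3 (bromide SN2 at methyl) removes the three aryl methyl ethers, while diaryl ether bonds are inert to it.

**Compound list**
1 | 2-fluoroisophthalaldehyde (2-fluorobenzene-1,3-dicarbaldehyde) | O=Cc1cccc(C=O)c1F | starting material
2 | (E,E)-N,N'-di-tert-butyl bis(aldimine) of 1 | CC(C)(C)/N=C/c1cccc(/C=N/C(C)(C)C)c1F | intermediate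
3 | 5-(pinacolboryl) derivative of bis(aldimine) 2 | CC(C)(C)/N=C/c1cc(B2OC(C)(C)C(C)(C)O2)cc(/C=N/C(C)(C)C)c1F | intermediate
4 | 2-fluoro-5-(4,4,5,5-tetramethyl-1,3,2-dioxaborolan-2-yl)isophthalaldehyde | O=Cc1cc(B2OC(C)(C)C(C)(C)O2)cc(C=O)c1F | intermediate
5 | 3,4,5-trimethoxyphenol | COc1cc(O)cc(OC)c1OC | starting material
6 | E–D dimer boronate: 5-(pinacolboryl)-2-(3,4,5-trimethoxyphenoxy)isophthalaldehyde | COc1cc(Oc2c(C=O)cc(B3OC(C)(C)C(C)(C)O3)cc2C=O)cc(OC)c1OC | intermediate
7 | E–D phenol: 5-hydroxy-2-(3,4,5-trimethoxyphenoxy)isophthalaldehyde | COc1cc(Oc2c(C=O)cc(O)cc2C=O)cc(OC)c1OC | intermediate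
8 | E–D–C trimer boronate (tetra-aldehyde, terminal Bpin) | COc1cc(Oc2c(C=O)cc(Oc3c(C=O)cc(B4OC(C)(C)C(C)(C)O4)cc3C=O)cc2C=O)cc(OC)c1OC | intermediate
9 | E–D–C phenol: 5-(2,6-diformyl-4-hydroxyphenoxy)-2-(3,4,5-trimethoxyphenoxy)isophthalaldehyde | COc1cc(Oc2c(C=O)cc(Oc3c(C=O)cc(O)cc3C=O)cc2C=O)cc(OC)c1OC | intermediate
10 | E–D–C–B tetramer boronate (hexa-aldehyde, terminal Bpin) | COc1cc(Oc2c(C=O)cc(Oc3c(C=O)cc(Oc4c(C=O)cc(B5OC(C)(C)C(C)(C)O5)cc4C=O)cc3C=O)cc2C=O)cc(OC)c1OC | intermediate
11 | E–D–C–B phenol (hexa-aldehyde, terminal 4-OH) | COc1cc(Oc2c(C=O)cc(Oc3c(C=O)cc(Oc4c(C=O)cc(O)cc4C=O)cc3C=O)cc2C=O)cc(OC)c1OC | intermediate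
12 | E–D–C–B–A pentamer octa-aldehyde boronate | COc1cc(Oc2c(C=O)cc(Oc3c(C=O)cc(Oc4c(C=O)cc(Oc5c(C=O)cc(B6OC(C)(C)C(C)(C)O6)cc5C=O)cc4C=O)cc3C=O)cc2C=O)cc(OC)c1OC | intermediate
13 | pentamer octakis(formate) aryl pinacol borate | COc1cc(Oc2c(OC=O)cc(Oc3c(OC=O)cc(Oc4c(OC=O)cc(Oc5c(OC=O)cc(OB6OC(C)(C)C(C)(C)O6)cc5OC=O)cc4OC=O)cc3OC=O)cc2OC=O)cc(OC)c1OC | intermediate
14 | pentamer nonaol with ring E as 3,4,5-trimethoxyphenyl | COc1cc(Oc2c(O)cc(Oc3c(O)cc(Oc4c(O)cc(Oc5c(O)cc(O)cc5O)cc4O)cc3O)cc2O)cc(OC)c1OC | intermediate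
15 | CNP0308003.0 (achiral) | Oc1cc(O)c(Oc2cc(O)c(Oc3cc(O)c(Oc4cc(O)c(Oc5cc(O)c(O)c(O)c5)c(O)c4)c(O)c3)c(O)c2)c(O)c1 | target

**Step count and risks**
Total step count: 7. Longest linear sequence: 7 steps (1 to 15).

The three steps most likely to fail:

Step 1. The borylation may reduce the imine or aldehyde groups, or t-BuNH2 may displace the activated fluoride. The fallback sets out from 1 and comes back to the route at 4. It replaces C–H activation with electrophilic substitution and cross-coupling: NBS in conc. H2SO4 at 60 °C brominates C5 (para to F, meta to both CHO) to give 5-bromo-2-fluoroisophthalaldehyde F1, and Miyaura borylation (B2pin2, Pd(dppf)Cl2, KOAc, dioxane, 85 °C) converts it into 4.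

Step 3. This is the first coupling in which the weakly nucleophilic 3,5-diformylphenoxide must react while the boronate survives base; protodeboronation or ether exchange at the activated aryl ether carbons would erode it. The fallback sets out from 4 and comes back at 9, and it removes boron from the basic step. NMO oxidises 4 to 2-fluoro-5-hydroxyisophthalaldehyde F2, MOMCl with i-Pr2NEt gives 2-fluoro-5-(methoxymethoxy)isophthalaldehyde F3, SNAr of 7 with F3 (K2CO3, DMSO, 60 °C) gives the MOM-protected E–D–C trimer F4, and 6 M HCl in THF at 40 °C releases 9. The same monomer F3 can serve steps 4 and 5 if needed.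

Step 6. In the ninefold oxidation, hydride migration on the electron-poor rings would give carboxylic acids instead of formates. The fallback sets out from 12 and comes back at 14, and it swaps aldehyde for ketone Baeyer–Villiger so that only aryl and methyl compete for migration. NMO gives the pentamer phenol octa-aldehyde F5, excess MeMgBr (THF, −78 to 0 °C) gives the octakis(1-hydroxyethyl) phenol F6 as a diastereomer mixture whose stereocentres vanish in the next operation, MnO2 gives the octa-acetyl phenol F7, CF3CO3H (TFAA, urea·H2O2, Na2HPO4, CH2Cl2) gives the octa-acetate F8, and HCl in MeOH gives 14.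

**Further compounds**
F1 | step 1 | 5-bromo-2-fluoroisophthalaldehyde | O=Cc1cc(Br)cc(C=O)c1F
F2 | step 3 | 2-fluoro-5-hydroxyisophthalaldehyde | O=Cc1cc(O)cc(C=O)c1F
F3 | step 3 | 2-fluoro-5-(methoxymethoxy)isophthalaldehyde | COCOc1cc(C=O)c(F)c(C=O)c1
F4 | step 3 | MOM-protected E–D–C trimer tetra-aldehyde | COCOc1cc(C=O)c(Oc2cc(C=O)c(Oc3cc(OC)c(OC)c(OC)c3)c(C=O)c2)c(C=O)c1
F5 | step 6 | pentamer phenol octa-aldehyde | COc1cc(Oc2c(C=O)cc(Oc3c(C=O)cc(Oc4c(C=O)cc(Oc5c(C=O)cc(O)cc5C=O)cc4C=O)cc3C=O)cc2C=O)cc(OC)c1OC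
F6 | step 6 | pentamer phenol octakis(1-hydroxyethyl) compound (diastereomer mixture) | COc1cc(Oc2c(C(C)O)cc(Oc3c(C(C)O)cc(Oc4c(C(C)O)cc(Oc5c(C(C)O)cc(O)cc5C(C)O)cc4C(C)O)cc3C(C)O)cc2C(C)O)cc(OC)c1OC
F7 | step 6 | pentamer phenol octa-acetyl compound | COc1cc(Oc2c(C(C)=O)cc(Oc3c(C(C)=O)cc(Oc4c(C(C)=O)cc(Oc5c(C(C)=O)cc(O)cc5C(C)=O)cc4C(C)=O)cc3C(C)=O)cc2C(C)=O)cc(OC)c1OC
F8 | step 6 | pentamer phenol octa-acetate | COc1cc(Oc2c(OC(C)=O)cc(Oc3c(OC(C)=O)cc(Oc4c(OC(C)=O)cc(Oc5c(OC(C)=O)cc(O)cc5OC(C)=O)cc4OC(C)=O)cc3OC(C)=O)cc2OC(C)=O)cc(OC)c1OC
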